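## Structural features

The target is a 4-hydroxybenzoic acid whose ring carbon ortho to the phenol carries the chain ArCH2–CH=C(CH3)–CH2–CH2–, which ends at C2 of a 1,3,3-trimethyl-7-oxabicyclo[2.2.1]heptane. The bicycle is a cyclohexane held as a boat by O7, which bridges the methyl-bearing quaternary bridgehead C1 and the CH bridgehead C4. C3, between C4 and C2, is a gem-dimethyl carbon, so C2 is flanked by two fully substituted carbons. The stereocentres are C1 (R), C2 (S) and C4 (S): C1 and C2 are adjacent, C4 is one carbon further, the bridgeheads fix each other through the bridge, and the C2 chain is exo (on the face of O7). The trisubstituted olefin is (E) and separated from the arene by one CH2, so it must not migrate into conjugation. Fragile parts are the ortho-allylphenol (closes to a chroman under acid), the tertiary C1–O bond (ionises under strong acid) and the free phenol and acid, best unveiled last under base. The real difficulty is the congested, strained bicycle: substitution and enolate chemistry at C2 are excluded, so the chain must be attached there by a radical. The key step exploits the oxolane ring O7–C1–C6–C5–C4, which is an oxetane (O, C4, C5, C6) enlarged by the single carbon C1; C1 is delivered as a carbenoid tethered to the oxetane CH through the carbonyl carbon C2 and the gem-dimethyl carbon C3.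

## Logic of the disconnections

**26 ⇒ 24.** Only the O–Si bond of the phenol and the O–CH3 bond of the ester are cut. Both acidic groups stay masked through the organometallic steps. The forward step must be basic and non-acidic; it passes through 25.

**24 ⇒ 17 + 23.** The C(sp3)–C(sp2) bond between the second chain carbon and the methyl-bearing olefin carbon is cut. This splits the molecule into a bicyclic and an aromatic half of similar size and lets the olefin geometry be fixed beforehand in 23. The forward coupling must transfer a primary alkyl group from boron with retention at the alkenyl carbon.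

**23 ⇒ 21 ⇒ 20 ⇒ 19 ⇒ 18.** The carbon–iodine and vinylic C–H bonds of 23 are removed to the alkyne of 21, the silyl group is removed (20), the benzylic C–H is returned to C–OH (19), and the bond between the benzylic carbon and the alkyne is cut to 18 and a propynyl nucleophile. The aldehyde carbon of 18 thus becomes the benzylic CH2. The demand is a syn hydrometallation that places the metal on the methyl-bearing alkyne carbon.

**17 ⇒ 15 + 16.** The C2–CH2 bond is cut. C2 is neopentyl on both sides, so only a radical can form a bond there. The cut removes the chain and the C2 stereocentre. The C2 radical must add to 16 faster than it is reduced, and on the exo face.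

**15 ⇒ 13 ⇒ 12.** Only C–O functional-group changes at C2 (xanthate, alcohol, ketone). 12 keeps just the two bridgehead stereocentres, and the carbonyl marks the carbon of the later radical.

**12 ⇒ 10 (key).** The O7–C1 and C1–C6 bonds are cut. Both rings of the bicycle and the C1 stereocentre fall away, leaving a monocyclic oxetane with one stereocentre. The forward step needs ylide formation at the oxetane oxygen and migration of the oxetane CH2, not the CH.

**10 ⇒ 8 ⇒ 7.** The C=N2 unit is removed (diazo transfer needs prior activation of the ketone), then the bond between the carbonyl carbon and the ethyl group is cut. The ethyl group supplies C1 and its methyl group.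

**7 ⇒ 6 ⇒ 5 ⇒ 4.** The O–CH2 bond of the oxetane is cut to a secondary alcohol and a primary leaving group. The stereogenic C–O bond is not involved, so configuration is retained. Closure is placed at the amide stage so that the intermediate alkoxide cannot fragment by retro-aldol.

**4 ⇒ 3 ⇒ 1 + 2.** The amide returns to the ester, and the bond between the carbinol carbon and the gem-dimethyl carbon is cut (aldol). Two achiral commercial compounds remain. The forward step must be enantioselective for the (S) carbinol.

## Other disconnections considered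

**Alternative 1:** The cut is the ring bond between the carbinol carbon C(OH)(CH3) and the ring CH carrying the acetate arm, in the monocyclic cyclohexane A1, which still lacks the oxygen bridge.
- Forward step: SmI2 with HMPA and t-BuOH reduces the methyl ketone of the open-chain keto enoate A2 to a ketyl, which adds 6-exo to the enoate β-carbon.
- In favour: ketyl–olefin cyclisation is established chemistry, and it sets the chain-bearing stereocentre with a two-carbon stub during ring formation. It therefore avoids the late intermolecular radical addition at hindered C2. On both points it is the better plan. A2 can take its stereocentre from the same aldol as 3, so the source of chirality is equal.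
- Against: the ring-CH stereocentre must be induced across the quaternary carbon. In A1 the tertiary hydroxyl is trans to the C3 oxygen, so the bridge can only be closed later by ionising the tertiary carbinol under acid. That closure forms a strained ether in competition with elimination and with lactonisation onto the ester arm. The stub then needs two more carbons, and HMPA is a drawback.
- Comparison: the chosen plan makes both rings and the bridge in one step but on an untested shift; Alternative 1 uses known steps but leaves the hardest bond to a cationic closure. Roughly seven steps to A2, then cyclisation, desilylation, bridging and chain adjustment, should come to no fewer than the eleven steps to 17.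

**Alternative 2:** The cut is the C2–C3 bond of the bicycle together with the bond between the first and second chain carbons.
- Forward step: the tertiary alcohol of A4 (the furanoid linalool oxide isomer with vinyl and hydroxyisopropyl cis) is converted into its caesium oxalate A5. Oxidative fragmentation releases the tertiary radical, which adds 5-exo to the internal vinyl carbon; the primary radical is trapped by allenyltributylstannane A6 to give alkyne A3.
- In favour: A4 already holds the oxolane ring, both bridgehead substituents and the gem-dimethyl carbon. The bicycle with a four-carbon chain would be reached in about three steps, so on step economy it is clearly the better plan. A3 is also the substrate of Alternative 3.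
- Against: the cyclisation joins a tertiary radical to a carbon next to a quaternary centre, builds a strained ring and trades a tertiary for a primary radical. It should be slow and possibly reversible, and direct propargylation of the uncyclised radical by A6 competes. The C2 configuration depends on which vinyl rotamer cyclises, with no clear bias. A4 is needed as one of four stereoisomers, and a tin reagent is used.
- Comparison: both plans hinge on an unproven step. The chosen plan sets C2 by exo attack on a rigid bicycle and takes absolute configuration from a reagent-controlled aldol, which is more predictable; Alternative 2 is far shorter if its cascade works.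

**Alternative 3:** The cut is at the olefin: the C–CH3 bond and the vinyl–CH2Ar bond, back to alkyne A3, Me3Al and benzylic chloride A8.
- Forward step: Cp2ZrCl2-catalysed syn methylalumination of A3, then Pd(PPh3)4-catalysed coupling of the alkenylalane with A8, gives A7 in one flask.
- In favour: regiochemistry and (E) geometry follow from the mechanism of syn carboalumination of a terminal alkyne. This is better than hydrozirconation of internal alkyne 21, which relies on equilibration. A8 is three steps from 18 against four for 23, also better.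
- Against: it says nothing about the bicycle. It needs A3, two carbons more than 17 carries (from 15, a Giese addition to an enone plus an alkyne synthesis, two steps in place of one). Me3Al is pyrophoric and Lewis acidic toward the strained bridging ether.
- Comparison: overall step count is about equal, and both transfer alkene geometry with retention. The chosen plan keeps the ether away from strong Lewis acids; Alternative 3 could be grafted onto the chosen bicycle synthesis if step 15 or 16 failed.

Key step: step 8

**Remarks on the chemistry**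
- The descriptors were checked against the SMILES: the oxetane centre of 10 is (S), 12 is (1R,4S), and C2 of 26 is (S) with the chain exo. No structural correction was needed.
- An ethyl ketone does not accept a diazo group directly, so step 7 activates it as trifluoroacetyl derivative 9.
- The oxetane is closed on Weinreb amide 6, before the ketone exists, because a β-alkoxide next to a ketone with an α-quaternary carbon is prone to retro-aldol cleavage.
- The methyl group on the carbenoid carbon opens a 1,2-hydride shift, which step 8 must suppress.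
- 2 is bought as such, which saves the enol silylation of methyl isobutyrate.
- Assumption: the (3S) sense of step 1 follows the accepted open transition-state model for the D-valine-derived promoter; if the sense were opposite, the L-valine promoter would be used with no other change.

## Route

Step 1
Reactants: 1 3-(benzyloxy)propanal; 2 [(1-methoxy-2-methylprop-1-en-1-yl)oxy]trimethylsilane
Product: 3 methyl (3S)-5-(benzyloxy)-3-hydroxy-2,2-dimethylpentanoate
Conditions: N-tosyl-D-valine (1 equiv), BH3·THF (1 equiv), CH2Cl2, 0 °C to rt; then 1 and 2, −78 °C; aq. NaHCO3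
Reagents that add atoms: none
Why: Kiyooka-type enantioselective Mukaiyama aldol: the aldehyde binds to boron of the D-valine-derived oxazaborolidinone anti to the isopropyl group and the silyl ketene acetal attacks the open carbonyl face through an open transition state, which should set C3 as (S); this donor with β-alkoxy aldehydes is well precedented.

Step 2
Reactants: 3 methyl (3S)-5-(benzyloxy)-3-hydroxy-2,2-dimethylpentanoate
Product: 4 (3S)-5-(benzyloxy)-3-hydroxy-N-methoxy-N,2,2-trimethylpentanamide
Conditions: Me(MeO)NH·HCl, i-PrMgCl, THF, −15 to 0 °C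
Reagents that add atoms: N,O-dimethylhydroxylamine hydrochloride, CNOC.Cl
Why: Ester aminolysis by the chloromagnesium amide (Weinreb amide formation), helped at the hindered ester by the neighbouring magnesium alkoxide; the amide is chosen because its enolate is too poor a leaving group for retro-aldol cleavage in step 5.

Step 3
Reactants: 4 (3S)-5-(benzyloxy)-3-hydroxy-N-methoxy-N,2,2-trimethylpentanamide
Product: 5 (3S)-3,5-dihydroxy-N-methoxy-N,2,2-trimethylpentanamide
Conditions: H2 (1 atm), Pd/C (10%), EtOAc, rt
Reagents that add atoms: none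
Why: Hydrogenolysis of the benzyl ether under neutral conditions leaves the N–O bond and the carbinol centre untouched; 5 is taken on at once to avoid lactonisation.

Step 4
Reactants: 5 (3S)-3,5-dihydroxy-N-methoxy-N,2,2-trimethylpentanamide
Product: 6 (3S)-3-hydroxy-5-[methoxy(methyl)amino]-4,4-dimethyl-5-oxopentyl 4-methylbenzenesulfonate
Conditions: TsCl (1.1 equiv), pyridine, CH2Cl2, 0 °C
Reagents that add atoms: 4-methylbenzenesulfonyl chloride, Cc1ccc(cc1)S(=O)(=O)Cl
Why: Sulfonylation distinguishes the unhindered primary hydroxyl from the neopentyl secondary one; 6 is used without storage because the amide oxygen could slowly displace the tosylate.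

Step 5
Reactants: 6 (3S)-3-hydroxy-5-[methoxy(methyl)amino]-4,4-dimethyl-5-oxopentyl 4-methylbenzenesulfonate
Product: 7 N-methoxy-N,2-dimethyl-2-[(2S)-oxetan-2-yl]propanamide
Conditions: NaH (1.2 equiv), THF, 0 °C to rt
Reagents that add atoms: none
Why: Intramolecular Williamson etherification (4-exo-tet): the secondary alkoxide displaces the primary tosylate, so the C–O bond at the stereocentre is never broken and it becomes (2S) of the oxetane with retention.

Step 6
Reactants: 7 N-methoxy-N,2-dimethyl-2-[(2S)-oxetan-2-yl]propanamide
Product: 8 2-methyl-2-[(2S)-oxetan-2-yl]pentan-3-one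
Conditions: EtMgBr (3 equiv), THF, 0 °C to rt; aq. NH4Cl
Reagents that add atoms: ethylmagnesium bromide, CC[Mg]Br
Why: Grignard addition to the Weinreb amide stops at the ketone through the stable magnesium chelate; the oxetane is inert to Grignard reagents at this temperature without added Lewis acid.

Step 7
Reactants: 8 2-methyl-2-[(2S)-oxetan-2-yl]pentan-3-one
Product: 10 2-diazo-4-methyl-4-[(2S)-oxetan-2-yl]pentan-3-one, via trifluoroacetyl diketone 9 (not isolated)
Conditions: LiN(SiMe3)2, THF, −78 °C; CF3CO2CH2CF3; dilute HCl wash, crude 9 taken on; 4-acetamidobenzenesulfonyl azide, Et3N, H2O, MeCN, rt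
Reagents that add atoms: 4-acetamidobenzenesulfonyl azide, CC(=O)Nc1ccc(cc1)S(=O)(=O)N=[N+]=[N-] (the N2 unit of 10); 2,2,2-trifluoroethyl trifluoroacetate, O=C(OCC(F)(F)F)C(F)(F)F (the trifluoroacetyl group of 9 only)
Why: Deacylative (detrifluoroacetylative) diazo transfer: the only enolisable position, the ethyl CH2, is trifluoroacetylated to 9, whose enolate attacks the sulfonyl azide and then passes the trifluoroacetyl group to nitrogen; the acetamido-substituted azide is the safer transfer reagent and 10 is kept in solution.

Step 8
Reactants: 10 2-diazo-4-methyl-4-[(2S)-oxetan-2-yl]pentan-3-one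
Product: 12 (1R,4S)-1,3,3-trimethyl-7-oxabicyclo[2.2.1]heptan-2-one, via oxonium ylide 11 (not isolated)
Conditions: Cu(CF3COCHCOCF3)2 [Cu(hfacac)2] (5 mol%), CH2Cl2, reflux, slow addition of 10
Reagents that add atoms: none
Why: Proposed new method: Cu(hfacac)2 decomposes the diazoketone to an electrophilic copper carbenoid, the oxetane oxygen held five atoms away by the gem-dimethyl tether attacks it to give bicyclic oxonium ylide 11, and strain-driven cleavage of the O–CH2 bond with recombination of that carbon at the ylide carbon (a [1,2]-Stevens shift) gives 12. The closest known reactions are the [1,2]-shifts of cyclic oxonium ylides from ether-tethered diazoketones, which give oxygen-bridged carbocycles, and the copper-catalysed intermolecular ring expansion of oxetanes to oxolanes by diazo esters; the intramolecular oxetane case leading to a [2.2.1] bicycle has not been shown. The first ring (O7–C1–C2–C3–C4, the 3-oxooxolane) closes by attack of oxygen on the carbenoid carbon through a five-membered transition state, and the second (O7–C1–C6–C5–C4, equally the cyclohexanone) by one-carbon ring expansion of the oxetane as C6 moves from oxygen to C1. C4 keeps its configuration because none of its bonds breaks, and the new stereocentre C1 is controlled by C4 through the bridge: oxygen and C6 can only join C1 on the face that C4 presents, so (4S) enforces (1R). Ylide formation must outrun 1,2-hydride migration from the carbenoid methyl and 1,5 C–H insertion, which the Lewis-basic oxetane oxygen, the Thorpe–Ingold effect of the gem-dimethyl group and the ylide-favouring fluorinated ligand should secure. The primary CH2 must migrate and not the ring-fusion CH; this is expected because only CH2 migration releases the oxetane strain without building a new four-membered ring (CH migration would give an oxolane-fused cyclobutanone), although the migrating carbon has no radical-stabilising group.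

Step 9
Reactants: 12 (1R,4S)-1,3,3-trimethyl-7-oxabicyclo[2.2.1]heptan-2-one
Product: 13 (1R,2R,4S)-1,3,3-trimethyl-7-oxabicyclo[2.2.1]heptan-2-ol
Conditions: NaBH4, MeOH, 0 °C to rt
Reagents that add atoms: none
Why: Hydride reduction of the hindered, non-enolisable ketone from the more open exo face (the side of O7), as with fenchone, should give mainly the endo alcohol; the C2 configuration is erased at the radical stage, so any exo epimer is carried along.

Step 10
Reactants: 13 (1R,2R,4S)-1,3,3-trimethyl-7-oxabicyclo[2.2.1]heptan-2-ol
Product: 15 O-[(1R,2R,4S)-1,3,3-trimethyl-7-oxabicyclo[2.2.1]heptan-2-yl] S-methyl carbonodithioate, via sodium xanthate 14 (not isolated)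
Conditions: NaH, imidazole (cat.), THF, reflux; CS2, rt; MeI, rt
Reagents that add atoms: carbon disulfide, S=C=S; iodomethane, CI
Why: Xanthate formation (alkoxide, CS2, then S-methylation) works for neopentyl-type alcohols and gives the radical precursor without any substitution at the blocked C2.

Step 11
Reactants: 15 O-[(1R,2R,4S)-1,3,3-trimethyl-7-oxabicyclo[2.2.1]heptan-2-yl] S-methyl carbonodithioate; 16 2-ethenyl-4,4,5,5-tetramethyl-1,3,2-dioxaborolane
Product: 17 4,4,5,5-tetramethyl-2-{2-[(1R,2S,4S)-1,3,3-trimethyl-7-oxabicyclo[2.2.1]heptan-2-yl]ethyl}-1,3,2-dioxaborolane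
Conditions: 16 (5 equiv), (Me3Si)3SiH (1.5 equiv, syringe pump), AIBN (0.2 equiv), PhCF3, 85 °C
Reagents that add atoms: none
Why: Barton–McCombie fragmentation coupled to a Giese addition: the silyl radical adds to C=S, the C2–O bond cleaves, the secondary radical adds to the unsubstituted terminus of the vinylboronate, and the α-boryl radical takes hydrogen from the silane. The C–C bond forms on the exo face (syn to O7), which lacks the endo hydrogens at C6 that shield the other face, and this sets C2 as (S).

Step 12
Reactants: 18 methyl 3-formyl-4-hydroxybenzoate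
Product: 19 methyl 4-hydroxy-3-[(1RS)-1-hydroxybut-2-yn-1-yl]benzoate
Conditions: CH3C≡CMgBr (2.5 equiv), THF, −20 to 0 °C; aq. NH4Cl
Reagents that add atoms: 1-propynylmagnesium bromide, CC#C[Mg]Br
Why: Grignard addition to the aldehyde; the first equivalent forms the magnesium phenoxide, which also deactivates the para ester so that only the aldehyde reacts, and the racemic carbinol centre is removed in step 13.

Step 13
Reactants: 19 methyl 4-hydroxy-3-[(1RS)-1-hydroxybut-2-yn-1-yl]benzoate
Product: 20 methyl 3-(but-2-yn-1-yl)-4-hydroxybenzoate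
Conditions: Et3SiH (3 equiv), CF3CO2H (10 equiv), CH2Cl2, −10 to 0 °C
Reagents that add atoms: none
Why: Ionic hydrogenation: acid ionises the benzylic, propargylic alcohol to a cation stabilised by the ortho oxygen, which takes hydride from the silane at the benzylic carbon and leaves the skipped alkyne.

Step 14
Reactants: 20 methyl 3-(but-2-yn-1-yl)-4-hydroxybenzoate
Product: 21 methyl 3-(but-2-yn-1-yl)-4-{[tri(propan-2-yl)silyl]oxy}benzoate
Conditions: i-Pr3SiCl (1.2 equiv), imidazole, DMF, rt
Reagents that add atoms: chlorotri(propan-2-yl)silane, CC(C)[Si](Cl)(C(C)C)C(C)C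
Why: Silylation masks the acidic O–H before hydrozirconation and keeps a phenoxide from intercepting the alkenylpalladium species in step 16; the bulky silyl group is chosen to survive aqueous phosphate.

Step 15
Reactants: 21 methyl 3-(but-2-yn-1-yl)-4-{[tri(propan-2-yl)silyl]oxy}benzoate
Product: 23 methyl 3-[(2E)-3-iodobut-2-en-1-yl]-4-{[tri(propan-2-yl)silyl]oxy}benzoate, via alkenylzirconocene 22 (not isolated)
Conditions: Cp2Zr(H)Cl (2.2 equiv), THF, rt to 45 °C; then I2, 0 °C
Reagents that add atoms: iodine, II; chloridobis(cyclopentadienyl)hydridozirconium, [H][Zr](Cl)(C1C=CC=C1)C1C=CC=C1 (the zirconium of 22 only)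
Why: Hydrozirconation (syn addition of Zr–H) then iodinolysis with retention; with excess reagent and gentle heating the alkenylzirconium isomers equilibrate to the one with zirconium on the less hindered, methyl-bearing carbon, so H and iodine end up cis and the iodide is (E).

Step 16
Reactants: 17 4,4,5,5-tetramethyl-2-{2-[(1R,2S,4S)-1,3,3-trimethyl-7-oxabicyclo[2.2.1]heptan-2-yl]ethyl}-1,3,2-dioxaborolane; 23 methyl 3-[(2E)-3-iodobut-2-en-1-yl]-4-{[tri(propan-2-yl)silyl]oxy}benzoate
Product: 24 methyl 3-[(2E)-3-methyl-5-[(1R,2S,4S)-1,3,3-trimethyl-7-oxabicyclo[2.2.1]heptan-2-yl]pent-2-en-1-yl]-4-{[tri(propan-2-yl)silyl]oxy}benzoate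
Conditions: Pd(OAc)2 (5 mol%), RuPhos (2-dicyclohexylphosphino-2′,6′-diisopropoxybiphenyl, 10 mol%), K3PO4 (3 equiv), toluene/H2O (10:1), 80 °C
Reagents that add atoms: none
Why: B-alkyl Suzuki–Miyaura coupling of a primary alkyl pinacol boronate with an alkenyl iodide: oxidative addition and reductive elimination go with retention, so the (E) geometry of 23 is carried into 24, and the bulky electron-rich phosphine speeds transmetallation ahead of β-hydride elimination.

Step 17
Reactants: 24 methyl 3-[(2E)-3-methyl-5-[(1R,2S,4S)-1,3,3-trimethyl-7-oxabicyclo[2.2.1]heptan-2-yl]pent-2-en-1-yl]-4-{[tri(propan-2-yl)silyl]oxy}benzoate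
Product: 26 4-hydroxy-3-[(2E)-3-methyl-5-[(1R,2S,4S)-1,3,3-trimethyl-7-oxabicyclo[2.2.1]heptan-2-yl]pent-2-en-1-yl]benzoic acid, via phenol methyl ester 25 (not isolated)
Conditions: Bu4NF (1.2 equiv), THF, 0 °C; then LiOH·H2O (5 equiv), MeOH/H2O, 45 °C; 1 M HCl to pH 4 at 0 °C
Reagents that add atoms: lithium hydroxide, [Li+].[OH-] (the hydroxide oxygen ends in the carboxyl group)
Why: Fluoride cleaves the aryl silyl ether and hydroxide then saponifies the methyl ester in the same flask; only base and a cold, mild acidification are used, so the ortho-allylphenol cannot close to a chroman and the bridging ether is not ionised.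

## Compound list

1 | 3-(benzyloxy)propanal | O=CCCOCc1ccccc1 | starting material
2 | [(1-methoxy-2-methylprop-1-en-1-yl)oxy]trimethylsilane | COC(=C(C)C)O[Si](C)(C)C | starting material
3 | methyl (3S)-5-(benzyloxy)-3-hydroxy-2,2-dimethylpentanoate | COC(=O)C(C)(C)[C@@H](O)CCOCc1ccccc1 | intermediate
4 | (3S)-5-(benzyloxy)-3-hydroxy-N-methoxy-N,2,2-trimethylpentanamide | CON(C)C(=O)C(C)(C)[C@@H](O)CCOCc1ccccc1 | intermediate
5 | (3S)-3,5-dihydroxy-N-methoxy-N,2,2-trimethylpentanamide | CON(C)C(=O)C(C)(C)[C@@H](O)CCO | intermediate
6 | (3S)-3-hydroxy-5-[methoxy(methyl)amino]-4,4-dimethyl-5-oxopentyl 4-methylbenzenesulfonate | CON(C)C(=O)C(C)(C)[C@@H](O)CCOS(=O)(=O)c1ccc(C)cc1 | intermediate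
7 | N-methoxy-N,2-dimethyl-2-[(2S)-oxetan-2-yl]propanamide | CON(C)C(=O)C(C)(C)[C@@H]1CCO1 | intermediate
8 | 2-methyl-2-[(2S)-oxetan-2-yl]pentan-3-one | CCC(=O)C(C)(C)[C@@H]1CCO1 | intermediate
9 | 1,1,1-trifluoro-3,5-dimethyl-5-[(2S)-oxetan-2-yl]hexane-2,4-dione (C3 epimers) | CC(C(=O)C(F)(F)F)C(=O)C(C)(C)[C@@H]1CCO1 | intermediate (not isolated)
10 | 2-diazo-4-methyl-4-[(2S)-oxetan-2-yl]pentan-3-one | CC(=[N+]=[N-])C(=O)C(C)(C)[C@@H]1CCO1 | intermediate
11 | (5S)-2,4,4-trimethyl-3-oxo-1-oxoniabicyclo[3.2.0]heptan-2-ide | C[C-]1C(=O)C(C)(C)[C@@H]2CC[O+]12 | intermediate (not isolated)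
12 | (1R,4S)-1,3,3-trimethyl-7-oxabicyclo[2.2.1]heptan-2-one | O=C1C(C)(C)[C@@H]2CC[C@@]1(C)O2 | intermediate
13 | (1R,2R,4S)-1,3,3-trimethyl-7-oxabicyclo[2.2.1]heptan-2-ol | O[C@@H]1C(C)(C)[C@@H]2CC[C@@]1(C)O2 | intermediate
14 | sodium O-[(1R,2R,4S)-1,3,3-trimethyl-7-oxabicyclo[2.2.1]heptan-2-yl] carbonodithioate | [Na+].[S-]C(=S)O[C@@H]1C(C)(C)[C@@H]2CC[C@@]1(C)O2 | intermediate (not isolated)
15 | O-[(1R,2R,4S)-1,3,3-trimethyl-7-oxabicyclo[2.2.1]heptan-2-yl] S-methyl carbonodithioate | CSC(=S)O[C@@H]1C(C)(C)[C@@H]2CC[C@@]1(C)O2 | intermediate
16 | 2-ethenyl-4,4,5,5-tetramethyl-1,3,2-dioxaborolane | C=CB1OC(C)(C)C(C)(C)O1 | starting material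
17 | 4,4,5,5-tetramethyl-2-{2-[(1R,2S,4S)-1,3,3-trimethyl-7-oxabicyclo[2.2.1]heptan-2-yl]ethyl}-1,3,2-dioxaborolane | CC1(C)OB(CC[C@H]2C(C)(C)[C@@H]3CC[C@@]2(C)O3)OC1(C)C | intermediate
18 | methyl 3-formyl-4-hydroxybenzoate | COC(=O)c1ccc(O)c(C=O)c1 | starting material
19 | methyl 4-hydroxy-3-[(1RS)-1-hydroxybut-2-yn-1-yl]benzoate (racemic) | COC(=O)c1ccc(O)c(C(O)C#CC)c1 | intermediate
20 | methyl 3-(but-2-yn-1-yl)-4-hydroxybenzoate | COC(=O)c1ccc(O)c(CC#CC)c1 | intermediate
21 | methyl 3-(but-2-yn-1-yl)-4-{[tri(propan-2-yl)silyl]oxy}benzoate | COC(=O)c1ccc(O[Si](C(C)C)(C(C)C)C(C)C)c(CC#CC)c1 | intermediate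
22 | chloridobis(cyclopentadienyl)[(2E)-4-{5-(methoxycarbonyl)-2-{[tri(propan-2-yl)silyl]oxy}phenyl}but-2-en-2-yl]zirconium (cyclopentadienyl rings drawn σ-bonded) | COC(=O)c1ccc(O[Si](C(C)C)(C(C)C)C(C)C)c(C/C=C(\C)[Zr](Cl)(C2C=CC=C2)C2C=CC=C2)c1 | intermediate (not isolated)
23 | methyl 3-[(2E)-3-iodobut-2-en-1-yl]-4-{[tri(propan-2-yl)silyl]oxy}benzoate | COC(=O)c1ccc(O[Si](C(C)C)(C(C)C)C(C)C)c(C/C=C(\C)I)c1 | intermediate
24 | methyl 3-[(2E)-3-methyl-5-[(1R,2S,4S)-1,3,3-trimethyl-7-oxabicyclo[2.2.1]heptan-2-yl]pent-2-en-1-yl]-4-{[tri(propan-2-yl)silyl]oxy}benzoate | COC(=O)c1ccc(O[Si](C(C)C)(C(C)C)C(C)C)c(C/C=C(\C)CC[C@H]2C(C)(C)[C@@H]3CC[C@@]2(C)O3)c1 | intermediate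
25 | methyl 4-hydroxy-3-[(2E)-3-methyl-5-[(1R,2S,4S)-1,3,3-trimethyl-7-oxabicyclo[2.2.1]heptan-2-yl]pent-2-en-1-yl]benzoate | COC(=O)c1ccc(O)c(C/C=C(\C)CC[C@H]2C(C)(C)[C@@H]3CC[C@@]2(C)O3)c1 | intermediate (not isolated)
26 | 4-hydroxy-3-[(2E)-3-methyl-5-[(1R,2S,4S)-1,3,3-trimethyl-7-oxabicyclo[2.2.1]heptan-2-yl]pent-2-en-1-yl]benzoic acid | C/C(=C\Cc1cc(C(=O)O)ccc1O)CC[C@H]1C(C)(C)[C@@H]2CC[C@@]1(C)O2 | target

## Step count and least certain steps

Total: 17 steps. Longest linear sequence: 13 steps (steps 1–11, 16, 17); the aromatic branch is steps 12–15.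

**Step 8 (key step, proposed new method).** The carbenoid may undergo 1,2-hydride migration from its methyl group before the oxetane oxygen captures it. The ylide may also collapse by migration of the ring-fusion CH, by recombination at the enolate oxygen, or by elimination, because the primary migrating carbon is not radical-stabilised. Fallback with known chemistry, from 8 back to 12, forms the same two bonds stepwise and ionically. Aqueous HBr opens the oxetane of 8 at its unhindered CH2 to give (5S)-7-bromo-5-hydroxy-4,4-dimethylheptan-3-one F1. Bromination of the only enolisable position (pyridinium tribromide, AcOH) should give (5S)-2,7-dibromo-5-hydroxy-4,4-dimethylheptan-3-one F2. Its hydroxyl displaces the α-bromide (K2CO3, acetone) to give (5S)-5-(2-bromoethyl)-2,4,4-trimethyloxolan-3-one F3. KOt-Bu in THF then forms the only possible enolate, which is alkylated across the ring by the bromoethyl arm to close 12. The stereocentre is never touched and again dictates the bridgehead.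

**Step 11.** Hydrogen transfer from the silane to the hindered C2 radical may outrun its addition to the weakly activated vinylboronate, giving simple deoxygenation. Fallback from 15 back to 17: the same radical is trapped by methyl acrylate, a much faster acceptor ((Me3Si)3SiH, AIBN), to give methyl 3-[(1R,2S,4S)-1,3,3-trimethyl-7-oxabicyclo[2.2.1]heptan-2-yl]propanoate F4. Saponification (LiOH) gives 3-[(1R,2S,4S)-1,3,3-trimethyl-7-oxabicyclo[2.2.1]heptan-2-yl]propanoic acid F5. Esterification with N-hydroxyphthalimide (diisopropylcarbodiimide) gives 1,3-dioxo-1,3-dihydro-2H-isoindol-2-yl 3-[(1R,2S,4S)-1,3,3-trimethyl-7-oxabicyclo[2.2.1]heptan-2-yl]propanoate F6. Decarboxylative borylation (B2pin2, Cu(acac)2 cat., LiOH·H2O, MgCl2) then replaces the carboxyl carbon by boron to give 17.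

**Step 16.** Transmetallation of the primary alkyl pinacol boronate may be too slow, so that protodeboronation, β-hydride elimination or loss of the silyl ether under the basic aqueous conditions takes over. Fallback from 17 back to 24 uses a Negishi coupling. Oxidation of 17 (NaBO3, THF/H2O) gives 2-[(1R,2S,4S)-1,3,3-trimethyl-7-oxabicyclo[2.2.1]heptan-2-yl]ethan-1-ol F7. Iodination (I2, PPh3, imidazole) gives (1R,2S,4S)-2-(2-iodoethyl)-1,3,3-trimethyl-7-oxabicyclo[2.2.1]heptane F8. Zinc insertion (Zn, LiCl, THF) gives iodo{2-[(1R,2S,4S)-1,3,3-trimethyl-7-oxabicyclo[2.2.1]heptan-2-yl]ethyl}zinc F9, which couples with 23 under Pd(OAc)2 and 2-dicyclohexylphosphino-2′,6′-dimethoxybiphenyl without base to give 24.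

**Step 13.** The cation may be diverted by rearrangement of the propargylic system to an enone, or by attack of the free phenol, before hydride is delivered. Fallback from 18 back to 21 makes the benzylic–alkyne bond by substitution. Silylation of 18 (i-Pr3SiCl, imidazole) gives methyl 3-formyl-4-{[tri(propan-2-yl)silyl]oxy}benzoate F10. Reduction (NaBH4, MeOH, 0 °C) gives methyl 3-(hydroxymethyl)-4-{[tri(propan-2-yl)silyl]oxy}benzoate F11. Bromination (CBr4, PPh3) gives methyl 3-(bromomethyl)-4-{[tri(propan-2-yl)silyl]oxy}benzoate F12. Coupling with CH3C≡CMgBr under CuBr·SMe2 catalysis gives 21.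

## Further compounds

F1 | step 8 | (5S)-7-bromo-5-hydroxy-4,4-dimethylheptan-3-one | CCC(=O)C(C)(C)[C@@H](O)CCBr
F2 | step 8 | (5S)-2,7-dibromo-5-hydroxy-4,4-dimethylheptan-3-one (C2 epimers) | CC(Br)C(=O)C(C)(C)[C@@H](O)CCBr
F3 | step 8 | (5S)-5-(2-bromoethyl)-2,4,4-trimethyloxolan-3-one (C2 epimers) | CC1O[C@@H](CCBr)C(C)(C)C1=O
F4 | step 11 | methyl 3-[(1R,2S,4S)-1,3,3-trimethyl-7-oxabicyclo[2.2.1]heptan-2-yl]propanoate | COC(=O)CC[C@H]1C(C)(C)[C@@H]2CC[C@@]1(C)O2
F5 | step 11 | 3-[(1R,2S,4S)-1,3,3-trimethyl-7-oxabicyclo[2.2.1]heptan-2-yl]propanoic acid | OC(=O)CC[C@H]1C(C)(C)[C@@H]2CC[C@@]1(C)O2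
F6 | step 11 | 1,3-dioxo-1,3-dihydro-2H-isoindol-2-yl 3-[(1R,2S,4S)-1,3,3-trimethyl-7-oxabicyclo[2.2.1]heptan-2-yl]propanoate | O=C(CC[C@H]1C(C)(C)[C@@H]2CC[C@@]1(C)O2)ON1C(=O)c2ccccc2C1=O
F7 | step 16 | 2-[(1R,2S,4S)-1,3,3-trimethyl-7-oxabicyclo[2.2.1]heptan-2-yl]ethan-1-ol | OCC[C@H]1C(C)(C)[C@@H]2CC[C@@]1(C)O2
F8 | step 16 | (1R,2S,4S)-2-(2-iodoethyl)-1,3,3-trimethyl-7-oxabicyclo[2.2.1]heptane | ICC[C@H]1C(C)(C)[C@@H]2CC[C@@]1(C)O2
F9 | step 16 | iodo{2-[(1R,2S,4S)-1,3,3-trimethyl-7-oxabicyclo[2.2.1]heptan-2-yl]ethyl}zinc | I[Zn]CC[C@H]1C(C)(C)[C@@H]2CC[C@@]1(C)O2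
F10 | step 13 | methyl 3-formyl-4-{[tri(propan-2-yl)silyl]oxy}benzoate | COC(=O)c1ccc(O[Si](C(C)C)(C(C)C)C(C)C)c(C=O)c1
F11 | step 13 | methyl 3-(hydroxymethyl)-4-{[tri(propan-2-yl)silyl]oxy}benzoate | COC(=O)c1ccc(O[Si](C(C)C)(C(C)C)C(C)C)c(CO)c1
F12 | step 13 | methyl 3-(bromomethyl)-4-{[tri(propan-2-yl)silyl]oxy}benzoate | COC(=O)c1ccc(O[Si](C(C)C)(C(C)C)C(C)C)c(CBr)c1
A1 | alternative 1 | methyl 2-[(1S,3S,6S)-3-[(tert-butyldimethylsilyl)oxy]-6-hydroxy-2,2,6-trimethylcyclohexyl]acetate | COC(=O)C[C@H]1C(C)(C)[C@@H](O[Si](C)(C)C(C)(C)C)CC[C@]1(C)O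
A2 | alternative 1 | methyl (2E,5S)-5-[(tert-butyldimethylsilyl)oxy]-4,4-dimethyl-8-oxonon-2-enoate | COC(=O)/C=C/C(C)(C)[C@@H](O[Si](C)(C)C(C)(C)C)CCC(C)=O
A3 | alternative 2 | (1R,2S,4S)-2-(but-3-yn-1-yl)-1,3,3-trimethyl-7-oxabicyclo[2.2.1]heptane | C#CCC[C@H]1C(C)(C)[C@@H]2CC[C@@]1(C)O2
A4 | alternative 2 | 2-[(2S,5R)-5-ethenyl-5-methyloxolan-2-yl]propan-2-ol | OC(C)(C)[C@@H]1CC[C@@](C=C)(C)O1
A5 | alternative 2 | caesium 2-({2-[(2S,5R)-5-ethenyl-5-methyloxolan-2-yl]propan-2-yl}oxy)-2-oxoacetate | [Cs+].[O-]C(=O)C(=O)OC(C)(C)[C@@H]1CC[C@@](C=C)(C)O1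
A6 | alternative 2 | tributyl(propa-1,2-dien-1-yl)stannane | C=C=C[Sn](CCCC)(CCCC)CCCC
A7 | alternative 3 | methyl 4-[(tert-butyldimethylsilyl)oxy]-3-[(2E)-3-methyl-5-[(1R,2S,4S)-1,3,3-trimethyl-7-oxabicyclo[2.2.1]heptan-2-yl]pent-2-en-1-yl]benzoate | COC(=O)c1ccc(O[Si](C)(C)C(C)(C)C)c(C/C=C(\C)CC[C@H]2C(C)(C)[C@@H]3CC[C@@]2(C)O3)c1
A8 | alternative 3 | methyl 4-[(tert-butyldimethylsilyl)oxy]-3-(chloromethyl)benzoate | COC(=O)c1ccc(O[Si](C)(C)C(C)(C)C)c(CCl)c1
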